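Numbering used: lactone C12(=O)–C11(=C13H2) with the ring O on C6 and C11 on C7; carbocycle C1–C10; ester O on C8; CHO = C14 on C10; CH2OH = C15 on C4.
Retrosynthesis: (a) the C8 ester C–O bond and the silyl groups; (b) both lactone bonds O–C6 and C11–C7 at once, giving 2-bromoacrylic acid and a ten-membered ring diene; (c) ring bond C6=C7 (metathesis); (d) C1=C10 and C4=C5 (two Horner–Wadsworth–Emmons, HWE, olefinations); (e) C9–C10 and C3–C4 (phosphonate alkylations).
Enabling feature: C6 is at once the lactone carbinol and allylic to C4=C5, and O–C6 and C11–C7 are cis on the five-membered ring. The lactone is therefore the syn 1,2-adduct of an acrylic acid α-carbon/carboxylate pair across the C6=C7 end of a ring diene C4=C5–C6=C7, the allyl unit C4–C5–C6 handing C6 to the carboxylate.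
Forward: a C1–C6 diene aldehyde and a chiral C7–C10 phosphonate are joined at C1=C10; the ten-membered ring closes first (C6=C7), the lactone ring second (key step); then silyl-to-isovalerate exchange at O8 and release of C15–OH.
Stereochemistry: C8 comes from commercial (S)-but-3-ene-1,2-diol; both trisubstituted alkenes come from E-selective HWE reactions (carbonyl group trans to the chain, hence cis in the ring); C6=C7 is Z by ring constraint; C7 and C6 are set in the key step under control of C8 and the ring.
Key step: step 12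

Assumption: the SMILES is read as written, i.e. C6 R, C7 S, C8 R, which is a cis-fused lactone (H6 and H7 on the same side) with the C8 ester on the opposite ring face, and both ring alkenes cis with respect to the ring path (C2/C9 cis, C3/C6 cis).

Abbreviations: TBS = tert-butyldimethylsilyl, TBDPS = tert-butyldiphenylsilyl.

Step 1
Reactants: 1 triethyl phosphonoacetate; 2 3-bromo-1,1-dimethoxypropane
Product: 3 ethyl 2-(diethoxyphosphoryl)-5,5-dimethoxypentanoate
Conditions: NaH, DMF, 0 → 60 °C (1 in excess)
Reagents that add atoms: none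
Why: SN2 alkylation of the sodium phosphonoacetate carbanion by a primary bromide is the standard way to α-branched HWE reagents and forms the C3–C4 bond; excess 1 suppresses dialkylation.

Step 2
Reactants: 3 ethyl 2-(diethoxyphosphoryl)-5,5-dimethoxypentanoate; 4 acrolein
Product: 5 ethyl (2E)-2-(3,3-dimethoxypropyl)penta-2,4-dienoate
Conditions: NaH, THF, 0 °C; then 4, −78 → 0 °C
Reagents that add atoms: none
Why: Horner–Wadsworth–Emmons olefination of acrolein with an α-alkyl phosphonoacetate should give mainly the (E)-dienoate, with the ester carbon (C15) trans to the vinyl group (C6) and C3 cis to C6 as the ring requires; no stereocentre is formed.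

Step 3
Reactants: 5 ethyl (2E)-2-(3,3-dimethoxypropyl)penta-2,4-dienoate
Product: 6 (2E)-2-(3,3-dimethoxypropyl)penta-2,4-dien-1-ol
Conditions: i-Bu2AlH, CH2Cl2, −78 °C; aq. KNaC4H4O6 work-up
Reagents that add atoms: none
Why: 1,2-reduction of the conjugated ester by i-Bu2AlH at low temperature should give the allylic alcohol (C15–OH) and leave acetal and diene untouched.

Step 4
Reactants: 6 (2E)-2-(3,3-dimethoxypropyl)penta-2,4-dien-1-ol
Product: 7 tert-butyl{[(2E)-2-(3,3-dimethoxypropyl)penta-2,4-dien-1-yl]oxy}diphenylsilane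
Conditions: TBDPSCl, imidazole, DMF, 0 °C → rt
Reagents that add atoms: tert-butyl(chloro)diphenylsilane, CC(C)(C)[Si](Cl)(c1ccccc1)c1ccccc1
Why: routine silylation of the primary alcohol; the TBDPS ether is chosen because it should survive the acid step that removes the acetal and the fluoride step that later removes the C8 TBS group.

Step 5
Reactants: 7 tert-butyl{[(2E)-2-(3,3-dimethoxypropyl)penta-2,4-dien-1-yl]oxy}diphenylsilane
Product: 8 (4E)-4-[(tert-butyldiphenylsilyloxy)methyl]hepta-4,6-dienal
Conditions: TsOH·H2O (cat.), acetone/H2O, rt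
Reagents that add atoms: water, O
Why: mild acid hydrolysis of the dimethyl acetal should free the C1 aldehyde without touching the silyl ether or the diene.

Step 6
Reactants: 9 (2S)-but-3-ene-1,2-diol
Product: 10 (3S)-3,4-bis(tert-butyldimethylsilyloxy)but-1-ene
Conditions: TBSCl, imidazole, DMF, rt
Reagents that add atoms: tert-butyl(chloro)dimethylsilane, CC(C)(C)[Si](C)(C)Cl
Why: exhaustive silylation of the commercial diol; its stereocentre becomes C8 of the target (chiral pool) and is not touched in any later step.

Step 7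
Reactants: 10 (3S)-3,4-bis(tert-butyldimethylsilyloxy)but-1-ene
Product: 11 (2S)-2-(tert-butyldimethylsilyloxy)but-3-en-1-ol
Conditions: HF·pyridine, pyridine, THF, 0 °C
Reagents that add atoms: none
Why: buffered HF·pyridine cleaves a primary TBS ether much faster than a secondary one, a routine selective desilylation on steric grounds.

Step 8
Reactants: 11 (2S)-2-(tert-butyldimethylsilyloxy)but-3-en-1-ol; 12 diethyl {2-[methoxy(methyl)amino]-2-oxoethyl}phosphonate
Product: 14 diethyl {(4R)-4-(tert-butyldimethylsilyloxy)-1-[methoxy(methyl)amino]-1-oxohex-5-en-2-yl}phosphonate, via primary triflate 13 (not isolated)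
Conditions: Tf2O, 2,6-lutidine, CH2Cl2, −78 °C; cold solution transferred into 12 (excess) + NaH, THF, −78 → 0 °C
Reagents that add atoms: none
Why: the primary alcohol is activated as its triflate, which should alkylate the soft sodium phosphonate carbanion by SN2 at low temperature (C9–C10 bond) where a β-silyloxy halide would be too sluggish; the stereocentre is not involved (its descriptor changes from S to R only through the priority change).

Step 9
Reactants: 8 (4E)-4-[(tert-butyldiphenylsilyloxy)methyl]hepta-4,6-dienal; 14 diethyl {(4R)-4-(tert-butyldimethylsilyloxy)-1-[methoxy(methyl)amino]-1-oxohex-5-en-2-yl}phosphonate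
Product: 15 (2E,6E)-2-[(2R)-2-(tert-butyldimethylsilyloxy)but-3-en-1-yl]-6-[(tert-butyldiphenylsilyloxy)methyl]-N-methoxy-N-methylnona-2,6,8-trienamide
Conditions: NaH, THF, 0 °C → rt
Reagents that add atoms: none
Why: Horner–Wadsworth–Emmons olefination with the α-branched phosphonoamide should give mainly the (E)-trisubstituted enamide (C14 trans to C2, C9 cis to C2) under equilibrating sodium conditions; no stereocentre is formed.

Step 10
Reactants: 15 (2E,6E)-2-[(2R)-2-(tert-butyldimethylsilyloxy)but-3-en-1-yl]-6-[(tert-butyldiphenylsilyloxy)methyl]-N-methoxy-N-methylnona-2,6,8-trienamide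
Product: 16 (2E,6E)-2-[(2R)-2-(tert-butyldimethylsilyloxy)but-3-en-1-yl]-6-[(tert-butyldiphenylsilyloxy)methyl]nona-2,6,8-trienal
Conditions: i-Bu2AlH, THF, −78 °C; aq. KNaC4H4O6 work-up
Reagents that add atoms: none
Why: i-Bu2AlH reduces an N-methoxy-N-methylamide through its stable aluminium chelate directly to the aldehyde, so the C14 enal should arise without a separate oxidation and without touching the silyl ethers.

Step 11
Reactants: 16 (2E,6E)-2-[(2R)-2-(tert-butyldimethylsilyloxy)but-3-en-1-yl]-6-[(tert-butyldiphenylsilyloxy)methyl]nona-2,6,8-trienal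
Product: 17 (1E,5E,7Z,9R)-9-(tert-butyldimethylsilyloxy)-5-[(tert-butyldiphenylsilyloxy)methyl]cyclodeca-1,5,7-triene-1-carbaldehyde
Conditions: second-generation Grubbs catalyst RuCl2(=CHPh)(H2IMes)(PCy3) (10 mol%), toluene (1 mM), 80 °C
Reagents that add atoms: none
Why: ring-closing metathesis between the terminal diene CH2 and the allylic vinyl group releases ethene and should close the ten-membered ring at C6=C7; the two trisubstituted alkenes pre-bend the chain, and the new alkene should be Z as the less strained geometry next to the cis C4=C5 bond.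

Step 12
Reactants: 17 (1E,5E,7Z,9R)-9-(tert-butyldimethylsilyloxy)-5-[(tert-butyldiphenylsilyloxy)methyl]cyclodeca-1,5,7-triene-1-carbaldehyde; 18 2-bromoacrylic acid
Product: 19 (3aR,4R,6E,10E,11aR)-4-(tert-butyldimethylsilyloxy)-10-[(tert-butyldiphenylsilyloxy)methyl]-3-methylidene-2-oxo-2,3,3a,4,5,8,9,11a-octahydrocyclodeca[b]furan-6-carbaldehyde
Conditions: Pd(OAc)2 (10 mol%), Na2CO3, n-Bu4NCl, DMF, 60 °C, slow addition of 18
Reagents that add atoms: none
Why: Proposed new method: zerovalent palladium (formed in situ from Pd(OAc)2) should add oxidatively to the C–Br bond of 18, the resulting divalent 1-carboxyvinyl palladium should insert the C6=C7 end of the ring diene in a syn fashion (C11–C7 bond), and the η3-allyl palladium carboxylate over C6–C5–C4 should close the lactone by C–O reductive elimination at C6 through a six-membered oxapalladacycle, which restores C4=C5 and the zerovalent catalyst. The closest known reaction type is the palladium-catalysed heteroannulation of 1,3-dienes by aryl and vinylic halides that carry OH, NHR or CO2H (Heck insertion followed by intramolecular Tsuji–Trost-type capture); a 2-haloacrylic acid on a ten-membered trisubstituted diene has not been shown. The only ring closed is the γ-lactone, formally a 5-exo capture of the proximal allyl terminus C6 by the carboxylate (the 7-endo alternative at the fully substituted C4 is disfavoured). C7 is controlled by the C8 stereocentre: in the A(1,3)-minimised conformer (C8–H eclipsing C6=C7) the C8–C9 ring bond covers the inner face, so the vinyl group should enter on the peripheral face and end up trans to the C8 silyloxy group on the ring (the same sense as additions to 3-substituted cis-cyclooctenes); C6 is controlled by C7, because the carboxylate is delivered from palladium on the same face, and syn addition across the Z alkene gives the cis-fused lactone. The selectivities needed are diene over the enal alkene C1=C10 (trisubstituted and electron-poor, so insertion there is slow), C7 over C4 for C–C bond formation (C7 is the only diene terminus that bears hydrogen), and reductive elimination over β-hydride loss (after syn insertion no β-hydrogen at C7 is syn to palladium, and the C8 oxygen is kept as a silyl ether so that it cannot ionise).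

Step 13
Reactants: 19 (3aR,4R,6E,10E,11aR)-4-(tert-butyldimethylsilyloxy)-10-[(tert-butyldiphenylsilyloxy)methyl]-3-methylidene-2-oxo-2,3,3a,4,5,8,9,11a-octahydrocyclodeca[b]furan-6-carbaldehyde
Product: 20 (3aS,4R,6E,10E,11aR)-10-[(tert-butyldiphenylsilyloxy)methyl]-4-hydroxy-3-methylidene-2-oxo-2,3,3a,4,5,8,9,11a-octahydrocyclodeca[b]furan-6-carbaldehyde
Conditions: HF·pyridine, pyridine, THF, 0 °C → rt
Reagents that add atoms: none
Why: buffered HF·pyridine should remove the secondary TBS ether while the more acid-stable primary TBDPS ether, the enal and the α-methylene lactone remain (the descriptor at C3a changes only through priorities).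

Step 14
Reactants: 20 (3aS,4R,6E,10E,11aR)-10-[(tert-butyldiphenylsilyloxy)methyl]-4-hydroxy-3-methylidene-2-oxo-2,3,3a,4,5,8,9,11a-octahydrocyclodeca[b]furan-6-carbaldehyde; 21 3-methylbutanoic anhydride
Product: 22 (3aS,4R,6E,10E,11aR)-10-[(tert-butyldiphenylsilyloxy)methyl]-6-formyl-3-methylidene-2-oxo-2,3,3a,4,5,8,9,11a-octahydrocyclodeca[b]furan-4-yl 3-methylbutanoate
Conditions: DMAP (cat.), pyridine, CH2Cl2, 0 °C → rt
Reagents that add atoms: none
Why: DMAP-catalysed acylation of the secondary C8 alcohol with the anhydride installs the isovalerate with retention at C8; short, mild conditions should limit conjugate addition to the methylene lactone.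

Step 15
Reactants: 22 (3aS,4R,6E,10E,11aR)-10-[(tert-butyldiphenylsilyloxy)methyl]-6-formyl-3-methylidene-2-oxo-2,3,3a,4,5,8,9,11a-octahydrocyclodeca[b]furan-4-yl 3-methylbutanoate
Product: 23 (3aS,4R,6E,10E,11aR)-6-formyl-10-(hydroxymethyl)-3-methylidene-2-oxo-2,3,3a,4,5,8,9,11a-octahydrocyclodeca[b]furan-4-yl 3-methylbutanoate (target)
Conditions: HF·pyridine (excess, unbuffered), THF, rt
Reagents that add atoms: none
Why: acidic fluoride cleaves the primary allylic TBDPS ether and is compatible with enal, ester and α-methylene lactone, so the target should be released without base.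

Compound list
1 | triethyl phosphonoacetate | CCOC(=O)CP(=O)(OCC)OCC | starting material
2 | 3-bromo-1,1-dimethoxypropane | COC(CCBr)OC | starting material
3 | ethyl 2-(diethoxyphosphoryl)-5,5-dimethoxypentanoate (racemic) | CCOC(=O)C(CCC(OC)OC)P(=O)(OCC)OCC | intermediate
4 | acrolein | C=CC=O | starting material
5 | ethyl (2E)-2-(3,3-dimethoxypropyl)penta-2,4-dienoate | CCOC(=O)/C(CCC(OC)OC)=C/C=C | intermediate
6 | (2E)-2-(3,3-dimethoxypropyl)penta-2,4-dien-1-ol | OC/C(CCC(OC)OC)=C/C=C | intermediate
7 | tert-butyl{[(2E)-2-(3,3-dimethoxypropyl)penta-2,4-dien-1-yl]oxy}diphenylsilane | COC(OC)CC/C(CO[Si](c1ccccc1)(c1ccccc1)C(C)(C)C)=C\C=C | intermediate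
8 | (4E)-4-[(tert-butyldiphenylsilyloxy)methyl]hepta-4,6-dienal | O=CCC/C(CO[Si](c1ccccc1)(c1ccccc1)C(C)(C)C)=C\C=C | intermediate
9 | (2S)-but-3-ene-1,2-diol | C=C[C@H](O)CO | starting material
10 | (3S)-3,4-bis(tert-butyldimethylsilyloxy)but-1-ene | C=C[C@H](O[Si](C)(C)C(C)(C)C)CO[Si](C)(C)C(C)(C)C | intermediate
11 | (2S)-2-(tert-butyldimethylsilyloxy)but-3-en-1-ol | C=C[C@H](O[Si](C)(C)C(C)(C)C)CO | intermediate
12 | diethyl {2-[methoxy(methyl)amino]-2-oxoethyl}phosphonate | CCOP(=O)(CC(=O)N(C)OC)OCC | starting material
13 | (2S)-2-(tert-butyldimethylsilyloxy)but-3-en-1-yl trifluoromethanesulfonate (not isolated) | C=C[C@H](O[Si](C)(C)C(C)(C)C)COS(=O)(=O)C(F)(F)F | intermediate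
14 | diethyl {(4R)-4-(tert-butyldimethylsilyloxy)-1-[methoxy(methyl)amino]-1-oxohex-5-en-2-yl}phosphonate (both C2 epimers) | C=C[C@H](O[Si](C)(C)C(C)(C)C)CC(C(=O)N(C)OC)P(=O)(OCC)OCC | intermediate
15 | (2E,6E)-2-[(2R)-2-(tert-butyldimethylsilyloxy)but-3-en-1-yl]-6-[(tert-butyldiphenylsilyloxy)methyl]-N-methoxy-N-methylnona-2,6,8-trienamide | CON(C)C(=O)/C(C[C@@H](O[Si](C)(C)C(C)(C)C)C=C)=C/CC/C(CO[Si](c1ccccc1)(c1ccccc1)C(C)(C)C)=C\C=C | intermediate
16 | (2E,6E)-2-[(2R)-2-(tert-butyldimethylsilyloxy)but-3-en-1-yl]-6-[(tert-butyldiphenylsilyloxy)methyl]nona-2,6,8-trienal | O=C/C(C[C@@H](O[Si](C)(C)C(C)(C)C)C=C)=C/CC/C(CO[Si](c1ccccc1)(c1ccccc1)C(C)(C)C)=C\C=C | intermediate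
17 | (1E,5E,7Z,9R)-9-(tert-butyldimethylsilyloxy)-5-[(tert-butyldiphenylsilyloxy)methyl]cyclodeca-1,5,7-triene-1-carbaldehyde | O=C/C1=C/CC/C(CO[Si](c2ccccc2)(c2ccccc2)C(C)(C)C)=C\C=C/[C@H](O[Si](C)(C)C(C)(C)C)C1 | intermediate
18 | 2-bromoacrylic acid | C=C(Br)C(=O)O | starting material
19 | (3aR,4R,6E,10E,11aR)-4-(tert-butyldimethylsilyloxy)-10-[(tert-butyldiphenylsilyloxy)methyl]-3-methylidene-2-oxo-2,3,3a,4,5,8,9,11a-octahydrocyclodeca[b]furan-6-carbaldehyde (cis-fused lactone, C8 silyloxy group trans to it) | C=C1C(=O)O[C@@H]2/C=C(/CO[Si](c3ccccc3)(c3ccccc3)C(C)(C)C)CC/C=C(/C=O)C[C@@H](O[Si](C)(C)C(C)(C)C)[C@H]12 | intermediate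
20 | (3aS,4R,6E,10E,11aR)-10-[(tert-butyldiphenylsilyloxy)methyl]-4-hydroxy-3-methylidene-2-oxo-2,3,3a,4,5,8,9,11a-octahydrocyclodeca[b]furan-6-carbaldehyde | C=C1C(=O)O[C@@H]2/C=C(/CO[Si](c3ccccc3)(c3ccccc3)C(C)(C)C)CC/C=C(/C=O)C[C@@H](O)[C@H]12 | intermediate
21 | 3-methylbutanoic anhydride | CC(C)CC(=O)OC(=O)CC(C)C | starting material
22 | (3aS,4R,6E,10E,11aR)-10-[(tert-butyldiphenylsilyloxy)methyl]-6-formyl-3-methylidene-2-oxo-2,3,3a,4,5,8,9,11a-octahydrocyclodeca[b]furan-4-yl 3-methylbutanoate | C=C1C(=O)O[C@@H]2/C=C(/CO[Si](c3ccccc3)(c3ccccc3)C(C)(C)C)CC/C=C(/C=O)C[C@@H](OC(=O)CC(C)C)[C@H]12 | intermediate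
23 | (3aS,4R,6E,10E,11aR)-6-formyl-10-(hydroxymethyl)-3-methylidene-2-oxo-2,3,3a,4,5,8,9,11a-octahydrocyclodeca[b]furan-4-yl 3-methylbutanoate | C=C1C(=O)O[C@@H]2/C=C(/CO)CC/C=C(/C=O)C[C@@H](OC(=O)CC(C)C)[C@H]12 | target

Total step count: 15. Longest linear sequence: 12 steps (steps 1–5 and 9–15).

Steps most likely to fail

1. Step 12 (proposed new method). Insertion of the hindered, twisted ring diene may be slow, so that 18 is lost to dehydrobromination or polymerisation. The allyl palladium may lose a β-hydrogen from C3 or C15 instead of forming the C–O bond. The new methylene lactone may undergo a second Heck reaction, and the face selectivity at C7 may be incomplete.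

2. Step 11. Ring closure may lose out to oligomerisation, because the ruthenium vinylcarbene formed at the diene terminus is sluggish and the other alkene is shielded by the allylic silyloxy group. Ring contraction through the internal diene alkene is a further risk. Fallback, setting out from 8 and 14 and coming back at 17, closes the ring at C1=C10 instead of C6=C7. Z-selective cross-metathesis of the vinyl group of 14 with the terminal diene CH2 of 8, with the ruthenium dithiolate catalyst Ru(S2C6H2Cl2)(H2IMes)(=CH-C6H4-2-O-i-Pr), would give the seco aldehyde phosphonate F1. Intramolecular Horner–Wadsworth–Emmons reaction (LiCl, DBU, MeCN, 1 mM) should give the macrocyclic N-methoxy-N-methylamide F2, in which the ring enforces the cis arrangement of C2 and C9. Reduction with i-Bu2AlH (THF, −78 °C) would give 17.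

3. Step 13. Once O8 is free, acid may promote shift of the lactone acyl group from O6 to O8 (translactonisation to the 8,12-olide). The primary TBDPS ether may also be partly lost during the longer exposure that the hindered secondary TBS ether needs. Fallback, setting out from 17 and coming back at 22, changes the order so that O8 is never free next to the lactone. 17 would be desilylated (HF·pyridine, pyridine, THF, 0 °C) to the macrocyclic dienol F3 and acylated with 21 (DMAP, pyridine, CH2Cl2) to the macrocyclic isovalerate F4. The annulation with 18 would then be run under the phosphine-free conditions of step 12 (Pd(OAc)2, Na2CO3, n-Bu4NCl, DMF, 60 °C) and should give 22 directly. The price is the risk that zerovalent palladium ionises the dienylic ester, which is why this order is not the main route.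

Further compounds
F1 | step 11 | diethyl {(4R,5Z,7E)-4-(tert-butyldimethylsilyloxy)-7-[(tert-butyldiphenylsilyloxy)methyl]-1-[methoxy(methyl)amino]-1,10-dioxodeca-5,7-dien-2-yl}phosphonate | O=CCC/C(CO[Si](c1ccccc1)(c1ccccc1)C(C)(C)C)=C\C=C/[C@H](O[Si](C)(C)C(C)(C)C)CC(C(=O)N(C)OC)P(=O)(OCC)OCC
F2 | step 11 | (1E,5E,7Z,9R)-9-(tert-butyldimethylsilyloxy)-5-[(tert-butyldiphenylsilyloxy)methyl]-N-methoxy-N-methylcyclodeca-1,5,7-triene-1-carboxamide | CON(C)C(=O)/C1=C/CC/C(CO[Si](c2ccccc2)(c2ccccc2)C(C)(C)C)=C\C=C/[C@H](O[Si](C)(C)C(C)(C)C)C1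
F3 | step 13 | (1E,5E,7Z,9R)-5-[(tert-butyldiphenylsilyloxy)methyl]-9-hydroxycyclodeca-1,5,7-triene-1-carbaldehyde | O=C/C1=C/CC/C(CO[Si](c2ccccc2)(c2ccccc2)C(C)(C)C)=C\C=C/[C@H](O)C1
F4 | step 13 | (1R,2Z,4E,8E)-4-[(tert-butyldiphenylsilyloxy)methyl]-8-formylcyclodeca-2,4,8-trien-1-yl 3-methylbutanoate | O=C/C1=C/CC/C(CO[Si](c2ccccc2)(c2ccccc2)C(C)(C)C)=C\C=C/[C@H](OC(=O)CC(C)C)C1
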